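**Retrosynthetic overview**
Target ⇐ (O15 desilylation, O8 isobutyrylation, O8 desilylation) bis-silylated furanone ⇐ ten-membered allenyl ketone C3(=O)–C2H=C1=C10(C14)(C9): epoxidation of C1=C10 and closure of the ring-oxygen–C10 bond give ring A (furanone), the C1 ketone and the C10 centre in one operation; ring A is formed last.
Allenyl ketone ⇐ open-chain Z-vinyl iodide/allenal: NiCl2/CrCl2 closure of C3–C4, then oxidation; ring B (ten-membered carbocycle) is formed second.
Iodo-allenal ⇐ Z-iodo-enal (C4–C6, C15) + (Z)-2-(bromomethyl)enoate (C1–C3, C7–C14): zinc allylation/lactonisation at C6–C7; ring C (cis-fused α-methylene lactone) is formed first and C6, C7 are set from C8.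
Bromide ⇐ (aR)-allenol ⇐ alkynyl oxirane (anti-SN2′ methyl cuprate, centre-to-axis transfer) ⇐ (R)-glyceraldehyde acetonide + methyl (R)-glycidate (source of C8); iodo-enal ⇐ but-2-yne-1,4-diol.
Enabling feature: ring A is O–C3=C2–C1(=O)–C10, a vinylogous ester whose ring oxygen and C1 carbonyl are 1,3-related across C2; it is the cyclised, mono-oxygenated form of an allenyl ketone, and its only stereocentre, C10, is the disubstituted allene terminus (C14, C9), so an allene axis can be converted into the quaternary centre.

Key step: step 17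

Remark: the target numbering is used for all intermediates (C1 ketone, C3 enol-ether carbon, C6 lactone carbinol, C8 acyloxy carbon, C10 quaternary carbon, C11–C13 methylene-lactone carbons, C14 methyl, C15 hydroxymethyl); the target is 4Z,6S,7R,8R,10R with a cis-fused lactone; allene axes are given as aR and written in SMILES as =[C@]= with the allenic hydrogen explicit.

**Step 1**
Reactants: 1 (R)-2,2-dimethyl-1,3-dioxolane-4-carbaldehyde
Product: 2 (S)-4-ethynyl-2,2-dimethyl-1,3-dioxolane
Conditions: dimethyl (1-diazo-2-oxopropyl)phosphonate, K2CO3, MeOH, 0 °C → rt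
Reagents that add atoms: dimethyl (1-diazo-2-oxopropyl)phosphonate, CC(=O)C(=[N+]=[N-])P(=O)(OC)OC
Why: Seyferth–Gilbert homologation in the Ohira–Bestmann variant should convert the aldehyde into the terminal alkyne under mild carbonate conditions that leave the adjacent stereocentre untouched (the descriptor changes from R to S only because the priorities change).

**Step 2**
Reactants: 2 (S)-4-ethynyl-2,2-dimethyl-1,3-dioxolane; 3 methyl (R)-oxirane-2-carboxylate
Product: 5 methyl (2R)-5-[(4S)-2,2-dimethyl-1,3-dioxolan-4-yl]-2-hydroxypent-4-ynoate, via lithium acetylide 4 (not isolated)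
Conditions: n-BuLi, THF, −78 °C; BF3·OEt2; then 3, −78 °C
Reagents that add atoms: n-butyllithium, [Li]CCCC (lithium stays in 4 only)
Why: BF3-promoted alkynylation of a terminal epoxide (Yamaguchi–Hirao alkynylation) should open the glycidate at its unsubstituted carbon (C9), so the C8 stereocentre is carried over unchanged and the ester is not attacked at −78 °C.

**Step 3**
Reactants: 5 acetonide hydroxy ester
Product: 6 methyl (2R,6S)-2,6,7-trihydroxyhept-4-ynoate
Conditions: AcOH/H2O (4:1), 40 °C
Reagents that add atoms: none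
Why: acid-catalysed acetal hydrolysis should free the 1,2-diol without touching the methyl ester or either stereocentre.

**Step 4**
Reactants: 6 triol ester
Product: 8 methyl (2R)-2-hydroxy-5-[(2S)-oxiran-2-yl]pent-4-ynoate, via primary tosylate 7 (not isolated)
Conditions: TsCl, Bu2SnO (cat.), Et3N, CH2Cl2, 0 °C; then K2CO3, MeOH, 0 °C
Reagents that add atoms: p-toluenesulfonyl chloride, Cc1ccc(cc1)S(Cl)(=O)=O (the tosyl group stays in 7 only)
Why: stannylene-directed sulfonylation should pick the primary hydroxyl of the 1,2-diol, and intramolecular Williamson closure by the propargylic alkoxide then gives the oxirane with retention at the carbinol carbon (C2).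

**Step 5**
Reactants: 8 alkynyl oxirane
Product: 9 methyl (2R,aR)-2,7-dihydroxy-4-methylhepta-4,5-dienoate
Conditions: Me2CuLi (from MeLi and CuI, excess), Et2O, −78 → −40 °C; aq. NH4Cl
Reagents that add atoms: lithium dimethylcuprate, [Li+].C[Cu-]C
Why: anti-selective SN2′ substitution of a propargylic oxirane by an organocuprate should deliver the C14 methyl to C10 on the side opposite to the departing oxygen, so the (S) centre is translated into the (aR) allene axis, while the ester is inert to the cuprate at low temperature.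

**Step 6**
Reactants: 9 allenic diol
Product: 10 methyl (2R,aR)-4-methyl-2,7-bis(triethylsilyloxy)hepta-4,5-dienoate
Conditions: Et3SiCl, imidazole, DMF, 0 °C
Reagents that add atoms: chlorotriethylsilane, CC[Si](Cl)(CC)CC
Why: imidazole-promoted silylation should protect the C3 and C8 hydroxyls in one operation as ethers that can later be told apart (primary against secondary).

**Step 7**
Reactants: 10 bis-silyl ester
Product: 11 (2R,aR)-4-methyl-2,7-bis(triethylsilyloxy)hepta-4,5-dienal
Conditions: i-Bu2AlH, CH2Cl2, −78 °C; aq. potassium sodium tartrate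
Reagents that add atoms: none
Why: partial reduction of an α-silyloxy ester should stop at the aldehyde because the chelated tetrahedral aluminium adduct survives at −78 °C.

**Step 8**
Reactants: 11 C7 aldehyde; 12 methyl acrylate
Product: 13 methyl (4R,aR)-3-hydroxy-6-methyl-2-methylidene-4,9-bis(triethylsilyloxy)nona-6,7-dienoate (both C7 epimers)
Conditions: DABCO, MeOH (cat.), neat 12, rt
Reagents that add atoms: none
Why: the Morita–Baylis–Hillman reaction should attach C11–C13 to C7, and the new carbinol centre is of no consequence because it becomes sp2 in step 9.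

**Step 9**
Reactants: 13 Baylis–Hillman adduct
Product: 15 methyl (2Z,4R,aR)-2-(bromomethyl)-6-methyl-4,9-bis(triethylsilyloxy)nona-2,6,7-trienoate, via allylic mesylate 14 (not isolated)
Conditions: MsCl, Et3N, CH2Cl2, −20 °C; then LiBr, THF, 0 °C
Reagents that add atoms: methanesulfonyl chloride, CS(Cl)(=O)=O (the mesyl group stays in 14 only); lithium bromide, [Li+].[Br-]
Why: SN2′ displacement of the Baylis–Hillman mesylate by bromide should give the thermodynamically preferred (Z)-2-(bromomethyl)enoate (C8 cis to CH2Br) under conditions that spare the allene and the silyl ethers.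

**Step 10**
Reactants: 16 but-2-yne-1,4-diol
Product: 17 4-(tert-butyldimethylsilyloxy)but-2-yn-1-ol
Conditions: t-BuMe2SiCl (0.3 equiv), imidazole, THF, 0 °C, excess 16
Reagents that add atoms: tert-butylchlorodimethylsilane, CC(C)(C)[Si](C)(C)Cl
Why: silylation with the diol in excess should give the mono-ether, which differentiates the later C15 (protected) and C6 (free) oxygens.

**Step 11**
Reactants: 17 mono-silylated butynediol
Product: 19 (2Z)-4-(tert-butyldimethylsilyloxy)-3-iodobut-2-en-1-ol, via cyclic alkenylaluminate 18 (not isolated)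
Conditions: NaAlH2(OCH2CH2OMe)2, THF, 0 °C; then I2, −78 °C
Reagents that add atoms: sodium bis(2-methoxyethoxy)aluminium dihydride, [Na+].COCCO[AlH2-]OCCOC (aluminium stays in 18 only); iodine, II
Why: hydroxyl-directed trans-hydroalumination should place aluminium on the carbon remote from the free hydroxyl, and iodinolysis with retention then gives the vinyl iodide in which iodine (later replaced by C3) and C6 are cis, which fixes the 4Z geometry.

**Step 12**
Reactants: 19 iodo allylic alcohol
Product: 20 (2Z)-4-(tert-butyldimethylsilyloxy)-3-iodobut-2-enal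
Conditions: MnO2, CH2Cl2, rt
Reagents that add atoms: none
Why: allylic oxidation with MnO2 is neutral and should keep the Z-enal geometry if the aldehyde is used at once.

**Step 13**
Reactants: 15 (Z)-allylic bromide; 20 Z-iodo-enal
Product: 23 (4S,5R)-5-[(1Z)-3-(tert-butyldimethylsilyloxy)-2-iodoprop-1-en-1-yl]-3-methylidene-4-[(1R,aR)-3-methyl-1,6-bis(triethylsilyloxy)hexa-3,4-dien-1-yl]oxolan-2-one, via allylzinc bromide 21 (not isolated), via zinc alkoxide 22 (not isolated)
Conditions: Zn dust (activated), THF, 0 → 45 °C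
Reagents that add atoms: zinc, [Zn] (zinc stays in 21 and 22 only)
Why: in this Dreiding–Schmidt zinc allylation the chair transition state should place the C8-bearing substituent (cis to CH2Zn) axial, which gives the 6,7-syn adduct and hence the cis-lactone on ring closure of 22, and the aldehyde should attack the allylzinc face anti to the C9 chain in the conformer with H8 eclipsing the double bond (allylic 1,3-strain) and the silyloxy group outside, which gives the 7,8-anti relation of the target.

**Step 14**
Reactants: 23 cis-lactone vinyl iodide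
Product: 24 (4S,5R)-5-[(1Z)-3-(tert-butyldimethylsilyloxy)-2-iodoprop-1-en-1-yl]-3-methylidene-4-[(1R,aR)-3-methyl-6-oxo-1-(triethylsilyloxy)hexa-3,4-dien-1-yl]oxolan-2-one
Conditions: (COCl)2, DMSO, CH2Cl2, −78 °C; then 23, −78 → −40 °C; Et3N, −78 °C
Reagents that add atoms: none
Why: Swern conditions should cleave and oxidise the primary triethylsilyl ether directly to the aldehyde while the secondary triethylsilyl and the tert-butyldimethylsilyl ethers survive, so the sensitive allenal is unmasked in one operation and used cold.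

**Step 15**
Reactants: 24 iodo-allenal
Product: 25 3-hydroxy-15-(tert-butyldimethylsilyloxy)-8-(triethylsilyloxy)germacra-1(2),1(10),4Z,11(13)-tetraen-12,6-olide (allene aR; C6 C7 C8 as in the target; C3 epimers)
Conditions: CrCl2 (excess), NiCl2 (cat.), DMSO/THF, rt, high dilution
Reagents that add atoms: none
Why: Nozaki–Hiyama–Kishi coupling of the Z-vinyl iodide with the aldehyde should close ring B at C3–C4 chemoselectively beside the lactone and the allene, the cis-lactone holding both arms on one face, and the C3 carbinol configuration is irrelevant because it is oxidised next.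

**Step 16**
Reactants: 25 macrocyclic allenyl carbinol
Product: 26 15-(tert-butyldimethylsilyloxy)-3-oxo-8-(triethylsilyloxy)germacra-1(2),1(10),4Z,11(13)-tetraen-12,6-olide (allene aR)
Conditions: Dess–Martin periodinane, CH2Cl2, 0 °C
Reagents that add atoms: none
Why: Dess–Martin oxidation of the doubly allylic alcohol should give the cross-conjugated allenyl ketone under base-free conditions that avoid allene-to-diene isomerisation.

**Step 17**
Reactants: 26 macrocyclic allenyl ketone
Product: 28 15-O-tert-butyldimethylsilyl-8-O-triethylsilyl ether of the 8-O-deacyl target (C6 C7 C8 C10 as in the target), via allene oxide 27 (not isolated)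
Conditions: dimethyldioxirane (1.1 equiv, acetone solution), CH2Cl2, −78 → −20 °C
Reagents that add atoms: dimethyldioxirane, CC1(C)OO1
Why: Proposed new method: dimethyldioxirane should epoxidise the C1=C10 bond of the allenyl ketone (the only C=C bond not conjugated to a carbonyl group) from its outer side, syn to H2, to give alkylidene oxirane 27, whose C10–O bond lies in the plane of the s-cis C3 carbonyl oxygen; that oxygen opens the oxirane at the tertiary allylic C10 with inversion, and the resulting C1 oxyanion/C3 oxocarbenium pair collapses to the vinylogous ester, so that C1 becomes the ketone. The closest known reaction types are the dimethyldioxirane oxidation of allenes with capture of the allene oxide by a tethered hydroxyl or carboxyl group, and the halocyclisation of 1,2-allenyl ketones, in which the carbonyl oxygen adds to the same allene terminus while the electrophile goes to the central carbon. Ring A closes in a 5-exo-tet mode (the leaving oxirane oxygen stays outside the new ring), and this completes the oxygen bridge across ring B. C10 is set by axis-to-centre transfer: the oxygen enters in the plane of the C2 substituents from the C3 side while C14 and C9 keep their faces, so the (aR) axis can only give 10R. The step needs chemoselectivity for C1=C10 over C4=C5, C11=C13 and the product enol ether, which their conjugation to carbonyl groups, one equivalent of oxidant and low temperature should secure, and it needs the oxidant on the outer face, which ring B enforces by blocking the inner one.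

**Step 18**
Reactants: 28 bis-silylated furanone
Product: 29 15-O-tert-butyldimethylsilyl-8-O-deacyl target (free C8 hydroxyl)
Conditions: PPTS (cat.), MeOH/CH2Cl2, 0 °C
Reagents that add atoms: none
Why: acid-catalysed methanolysis should remove the secondary triethylsilyl ether much faster than the primary tert-butyldimethylsilyl ether.

**Step 19**
Reactants: 29 C8 alcohol
Product: 30 15-O-tert-butyldimethylsilyl ether of the target
Conditions: i-PrCOCl, pyridine, DMAP (cat.), CH2Cl2, 0 °C
Reagents that add atoms: isobutyryl chloride, CC(C)C(Cl)=O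
Why: DMAP-catalysed acylation should esterify the only free hydroxyl without touching a stereocentre.

**Step 20**
Reactants: 30 silylated target
Product: 31 (4Z,6S,7R,8R,10R)-15-hydroxy-8-isobutyryloxy-1-oxo-3,10-epoxygermacra-2,4,11(13)-trien-12,6-olide (target)
Conditions: HF·pyridine, pyridine, THF, 0 °C → rt
Reagents that add atoms: none
Why: buffered fluoride desilylation should free the C15 hydroxyl without affecting the isobutyrate, the α-methylene lactone or the furanone.

**Compound list**
1 | (R)-2,2-dimethyl-1,3-dioxolane-4-carbaldehyde | O=C[C@H]1COC(C)(C)O1 | starting material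
2 | (S)-4-ethynyl-2,2-dimethyl-1,3-dioxolane | C#C[C@H]1COC(C)(C)O1 | intermediate
3 | methyl (R)-oxirane-2-carboxylate | COC(=O)[C@H]1CO1 | starting material
4 | lithium acetylide of 2 (not isolated) | [Li]C#C[C@H]1COC(C)(C)O1 | intermediate
5 | methyl (2R)-5-[(4S)-2,2-dimethyl-1,3-dioxolan-4-yl]-2-hydroxypent-4-ynoate | COC(=O)[C@H](O)CC#C[C@H]1COC(C)(C)O1 | intermediate
6 | methyl (2R,6S)-2,6,7-trihydroxyhept-4-ynoate | COC(=O)[C@H](O)CC#C[C@H](O)CO | intermediate
7 | methyl (2R,6S)-2,6-dihydroxy-7-[(4-methylphenyl)sulfonyloxy]hept-4-ynoate (not isolated) | COC(=O)[C@H](O)CC#C[C@H](O)COS(=O)(=O)c1ccc(C)cc1 | intermediate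
8 | methyl (2R)-2-hydroxy-5-[(2S)-oxiran-2-yl]pent-4-ynoate | COC(=O)[C@H](O)CC#C[C@H]1CO1 | intermediate
9 | methyl (2R,aR)-2,7-dihydroxy-4-methylhepta-4,5-dienoate | COC(=O)[C@H](O)CC(C)=[C@]=C([H])CO | intermediate
10 | methyl (2R,aR)-4-methyl-2,7-bis(triethylsilyloxy)hepta-4,5-dienoate | COC(=O)[C@H](O[Si](CC)(CC)CC)CC(C)=[C@]=C([H])CO[Si](CC)(CC)CC | intermediate
11 | (2R,aR)-4-methyl-2,7-bis(triethylsilyloxy)hepta-4,5-dienal | O=C[C@H](O[Si](CC)(CC)CC)CC(C)=[C@]=C([H])CO[Si](CC)(CC)CC | intermediate
12 | methyl acrylate | C=CC(=O)OC | starting material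
13 | methyl (4R,aR)-3-hydroxy-6-methyl-2-methylidene-4,9-bis(triethylsilyloxy)nona-6,7-dienoate (both C7 epimers) | COC(=O)C(=C)C(O)[C@H](O[Si](CC)(CC)CC)CC(C)=[C@]=C([H])CO[Si](CC)(CC)CC | intermediate
14 | methyl (4R,aR)-3-(methylsulfonyloxy)-6-methyl-2-methylidene-4,9-bis(triethylsilyloxy)nona-6,7-dienoate (not isolated) | COC(=O)C(=C)C(OS(C)(=O)=O)[C@H](O[Si](CC)(CC)CC)CC(C)=[C@]=C([H])CO[Si](CC)(CC)CC | intermediate
15 | methyl (2Z,4R,aR)-2-(bromomethyl)-6-methyl-4,9-bis(triethylsilyloxy)nona-2,6,7-trienoate | COC(=O)/C(CBr)=C/[C@H](O[Si](CC)(CC)CC)CC(C)=[C@]=C([H])CO[Si](CC)(CC)CC | intermediate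
16 | but-2-yne-1,4-diol | OCC#CCO | starting material
17 | 4-(tert-butyldimethylsilyloxy)but-2-yn-1-ol | OCC#CCO[Si](C)(C)C(C)(C)C | intermediate
18 | sodium cyclic alkenyl(alkoxy)bis(2-methoxyethoxy)aluminate from 17 (not isolated) | [Na+].COCCO[Al-]1(OCCOC)OCC=C1CO[Si](C)(C)C(C)(C)C | intermediate
19 | (2Z)-4-(tert-butyldimethylsilyloxy)-3-iodobut-2-en-1-ol | OC/C=C(\I)CO[Si](C)(C)C(C)(C)C | intermediate
20 | (2Z)-4-(tert-butyldimethylsilyloxy)-3-iodobut-2-enal | O=C/C=C(\I)CO[Si](C)(C)C(C)(C)C | intermediate
21 | allylzinc bromide from 15 (not isolated) | COC(=O)/C(C[Zn]Br)=C/[C@H](O[Si](CC)(CC)CC)CC(C)=[C@]=C([H])CO[Si](CC)(CC)CC | intermediate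
22 | bromozinc alkoxide of the 6,7-syn-7,8-anti hydroxy ester (not isolated) | COC(=O)C(=C)[C@@H]([C@@H](O[Zn]Br)/C=C(\I)CO[Si](C)(C)C(C)(C)C)[C@H](O[Si](CC)(CC)CC)CC(C)=[C@]=C([H])CO[Si](CC)(CC)CC | intermediate
23 | (4S,5R)-5-[(1Z)-3-(tert-butyldimethylsilyloxy)-2-iodoprop-1-en-1-yl]-3-methylidene-4-[(1R,aR)-3-methyl-1,6-bis(triethylsilyloxy)hexa-3,4-dien-1-yl]oxolan-2-one | C=C1C(=O)O[C@@H](/C=C(\I)CO[Si](C)(C)C(C)(C)C)[C@H]1[C@H](O[Si](CC)(CC)CC)CC(C)=[C@]=C([H])CO[Si](CC)(CC)CC | intermediate
24 | (4S,5R)-5-[(1Z)-3-(tert-butyldimethylsilyloxy)-2-iodoprop-1-en-1-yl]-3-methylidene-4-[(1R,aR)-3-methyl-6-oxo-1-(triethylsilyloxy)hexa-3,4-dien-1-yl]oxolan-2-one | C=C1C(=O)O[C@@H](/C=C(\I)CO[Si](C)(C)C(C)(C)C)[C@H]1[C@H](O[Si](CC)(CC)CC)CC(C)=[C@]=C([H])C=O | intermediate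
25 | 3-hydroxy-15-(tert-butyldimethylsilyloxy)-8-(triethylsilyloxy)germacra-1(2),1(10),4Z,11(13)-tetraen-12,6-olide (allene aR; C6 C7 C8 as in the target; C3 epimers) | C=C1C(=O)O[C@H]2/C=C(/CO[Si](C)(C)C(C)(C)C)C(O)C([H])=[C@]=C(C)C[C@@H](O[Si](CC)(CC)CC)[C@@H]12 | intermediate
26 | 15-(tert-butyldimethylsilyloxy)-3-oxo-8-(triethylsilyloxy)germacra-1(2),1(10),4Z,11(13)-tetraen-12,6-olide (allene aR) | C=C1C(=O)O[C@H]2/C=C(/CO[Si](C)(C)C(C)(C)C)C(=O)C([H])=[C@]=C(C)C[C@@H](O[Si](CC)(CC)CC)[C@@H]12 | intermediate
27 | 1,10-epoxide of 26 (alkylidene oxirane, oxygen syn to H2; not isolated) | C=C1C(=O)O[C@H]2/C=C(/CO[Si](C)(C)C(C)(C)C)C(=O)/C=C3/O[C@@]3(C)C[C@@H](O[Si](CC)(CC)CC)[C@@H]12 | intermediate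
28 | 15-O-tert-butyldimethylsilyl-8-O-triethylsilyl ether of the 8-O-deacyl target | C=C1C(=O)O[C@H]2/C=C(/CO[Si](C)(C)C(C)(C)C)C3=CC(=O)[C@@](C)(C[C@@H](O[Si](CC)(CC)CC)[C@@H]12)O3 | intermediate
29 | 15-O-tert-butyldimethylsilyl-8-O-deacyl target | C=C1C(=O)O[C@H]2/C=C(/CO[Si](C)(C)C(C)(C)C)C3=CC(=O)[C@@](C)(C[C@@H](O)[C@@H]12)O3 | intermediate
30 | 15-O-tert-butyldimethylsilyl ether of the target | C=C1C(=O)O[C@H]2/C=C(/CO[Si](C)(C)C(C)(C)C)C3=CC(=O)[C@@](C)(C[C@@H](OC(=O)C(C)C)[C@@H]12)O3 | intermediate
31 | (4Z,6S,7R,8R,10R)-15-hydroxy-8-isobutyryloxy-1-oxo-3,10-epoxygermacra-2,4,11(13)-trien-12,6-olide | C=C1C(=O)O[C@H]2/C=C(/CO)C3=CC(=O)[C@@](C)(C[C@@H](OC(=O)C(C)C)[C@@H]12)O3 | target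

**Step count and risks**
Total step count: 20. Longest linear sequence: 17 steps (steps 1–9 and 13–20); steps 10–12 make the second fragment.

Step 17 (key step, proposed new method). What may go wrong: epoxidation at another double bond or a second epoxidation of 27 to a spiro-diepoxide, opening of 27 by an external nucleophile, or ring-opening of 27 to an oxyallyl species that loses the axial information. The fallback uses known chemistry, sets out from 26 and comes back at 28. Bromocyclisation of the 1,2-allenyl ketone with N-bromosuccinimide in wet MeCN at 0 °C (electrophilic halocyclisation: bromonium ion on the outer face of C1=C10, carbonyl oxygen to C10 on the same in-plane path, hence the same 10R centre) and capture of the cyclic oxocarbenium ion by water at C3 should give the bromo hemiketal 1-bromo-3-hydroxy-3,10-epoxy-15-(tert-butyldimethylsilyloxy)-8-(triethylsilyloxy)germacra-1,4Z,11(13)-trien-12,6-olide F1. Silver-assisted hydrolysis (AgOSO2CF3, 2,6-lutidine, wet acetone) should then ionise the hemiketal, add water at C1 and expel bromide to give 28.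

Step 13. What may go wrong: poor facial selectivity at the allylzinc carbon (7,8-syn isomer) or erosion of the 6,7-syn preference by metallotropic equilibration of 21. The fallback sets out from 15 and comes back at 23. Borylation of 15 with B2pin2 and Pd2(dba)3 (cat.) in DMSO should give the linear allylboronate methyl (2E,4R,aR)-6-methyl-2-[(4,4,5,5-tetramethyl-1,3,2-dioxaborolan-2-yl)methyl]-4,9-bis(triethylsilyloxy)nona-2,6,7-trienoate F2, whose double-bond geometry cannot equilibrate. Allylboration of 20 with Sc(OTf)3 (cat.) in toluene through a closed chair transition state, where a chiral Brønsted acid can be added to reinforce the aldehyde face, and cyclisation of the borate on warming should give 23.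

Step 15. What may go wrong: oligomerisation in place of ring closure, or reduction and isomerisation of the allenal while the ten-membered ring closes slowly. The fallback reverses the order of the two C–C bond formations, so that ring B is closed by allylation at C6–C7; it sets out from 13 (with 19) and comes back at 25. Acetylation of 13 (Ac2O, pyridine) should give methyl (4R,aR)-3-acetoxy-6-methyl-2-methylidene-4,9-bis(triethylsilyloxy)nona-6,7-dienoate F3, and Swern cleavage–oxidation of its primary silyl ether the allenal methyl (4R,aR)-3-acetoxy-6-methyl-2-methylidene-9-oxo-4-(triethylsilyloxy)nona-6,7-dienoate F4. Intermolecular CrCl2/NiCl2 coupling of F4 with 19 should give the diol methyl (4R,aR,10Z)-3-acetoxy-10-[(tert-butyldimethylsilyloxy)methyl]-9,12-dihydroxy-6-methyl-2-methylidene-4-(triethylsilyloxy)dodeca-6,7,10-trienoate F5, and selective oxidation of its primary allylic hydroxyl (TEMPO, PhI(OAc)2) the enal methyl (4R,aR,10Z)-3-acetoxy-10-[(tert-butyldimethylsilyloxy)methyl]-9-hydroxy-6-methyl-2-methylidene-12-oxo-4-(triethylsilyloxy)dodeca-6,7,10-trienoate F6. Intramolecular carbonyl allylation of F6 with Pd(PPh3)4 (cat.) and InI in THF (umpolung of the allylic acetate) followed by lactonisation should give 25.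

**Further compounds**
F1 | step 17 | 1-bromo-3-hydroxy-3,10-epoxy-15-(tert-butyldimethylsilyloxy)-8-(triethylsilyloxy)germacra-1,4Z,11(13)-trien-12,6-olide (10R; C3 epimers) | C=C1C(=O)O[C@H]2/C=C(/CO[Si](C)(C)C(C)(C)C)C3(O)C=C(Br)[C@@](C)(C[C@@H](O[Si](CC)(CC)CC)[C@@H]12)O3
F2 | step 13 | methyl (2E,4R,aR)-6-methyl-2-[(4,4,5,5-tetramethyl-1,3,2-dioxaborolan-2-yl)methyl]-4,9-bis(triethylsilyloxy)nona-2,6,7-trienoate | COC(=O)/C(CB1OC(C)(C)C(C)(C)O1)=C/[C@H](O[Si](CC)(CC)CC)CC(C)=[C@]=C([H])CO[Si](CC)(CC)CC
F3 | step 15 | methyl (4R,aR)-3-acetoxy-6-methyl-2-methylidene-4,9-bis(triethylsilyloxy)nona-6,7-dienoate | COC(=O)C(=C)C(OC(C)=O)[C@H](O[Si](CC)(CC)CC)CC(C)=[C@]=C([H])CO[Si](CC)(CC)CC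
F4 | step 15 | methyl (4R,aR)-3-acetoxy-6-methyl-2-methylidene-9-oxo-4-(triethylsilyloxy)nona-6,7-dienoate | COC(=O)C(=C)C(OC(C)=O)[C@H](O[Si](CC)(CC)CC)CC(C)=[C@]=C([H])C=O
F5 | step 15 | methyl (4R,aR,10Z)-3-acetoxy-10-[(tert-butyldimethylsilyloxy)methyl]-9,12-dihydroxy-6-methyl-2-methylidene-4-(triethylsilyloxy)dodeca-6,7,10-trienoate | COC(=O)C(=C)C(OC(C)=O)[C@H](O[Si](CC)(CC)CC)CC(C)=[C@]=C([H])C(O)/C(CO[Si](C)(C)C(C)(C)C)=C\CO
F6 | step 15 | methyl (4R,aR,10Z)-3-acetoxy-10-[(tert-butyldimethylsilyloxy)methyl]-9-hydroxy-6-methyl-2-methylidene-12-oxo-4-(triethylsilyloxy)dodeca-6,7,10-trienoate | COC(=O)C(=C)C(OC(C)=O)[C@H](O[Si](CC)(CC)CC)CC(C)=[C@]=C([H])C(O)/C(CO[Si](C)(C)C(C)(C)C)=C\C=O
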